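**Strategy.** With the ring numbered C1 (stereogenic CH), C2 (CMe2), C3–C5 (CH2) and C6 (C=CH2), everything rests on cutting two opposite ring bonds, C2–C3 and C6–C1. This pairs C1–C2, as a 3-methylbut-2-enoyl dienophile on a chiral oxazolidinone, with C3–C6, as an (E)-1-substituted buta-1,3-diene. One Lewis acid-promoted Diels–Alder reaction closes the ring, builds the quaternary carbon and sets C1. It exploits the 1,2-relation of C1 and the methylene-bearing C6 beside the gem-dimethyl carbon ("ortho" adduct). The diene carries a phenylsulfanylmethyl group that later becomes the exocyclic methylene, and the transient ring alkene is reduced. A sulfone alkylation then joins the C10 chain.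

Key step: step 4

Remark (assumption): the cycloadduct is drawn as the endo (cis) isomer. Its epimer at the sulfanylmethyl-bearing carbon would converge in step 7, because that carbon becomes sp2 there.

**Step 1**
Reactants: 1 (4R)-4-benzyl-1,3-oxazolidin-2-one; 2 3-methylbut-2-enoyl chloride
Product: 3 (4R)-4-benzyl-3-(3-methylbut-2-enoyl)-1,3-oxazolidin-2-one
Conditions: n-BuLi, THF, −78 °C; then 2, −78 → 0 °C
Reagents that add atoms: none
Why: N-acylation of the lithiated oxazolidinone by the acid chloride (imide formation) should proceed cleanly and touches no stereocentre.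

**Step 2**
Reactants: 4 penta-1,4-dien-3-ol
Product: 5 (3E)-5-bromopenta-1,3-diene
Conditions: 48% aq. HBr, 0 °C → rt
Reagents that add atoms: hydrogen bromide, Br
Why: allylic substitution with transposition (ionisation to the pentadienyl cation, bromide capture at the terminus) should give the conjugated primary (E)-bromide as the thermodynamic product.

**Step 3**
Reactants: 5 (3E)-5-bromopenta-1,3-diene
Product: 6 [(2E)-penta-2,4-dien-1-ylsulfanyl]benzene
Conditions: PhSNa, EtOH, 0 °C → rt
Reagents that add atoms: sodium benzenethiolate, [Na+].[S-]c1ccccc1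
Why: SN2 displacement of the primary allylic bromide by the soft thiolate should occur at the primary carbon and keep the (E)-diene conjugated.

**Step 4**
Reactants: 3 (4R)-4-benzyl-3-(3-methylbut-2-enoyl)-1,3-oxazolidin-2-one; 6 [(2E)-penta-2,4-dien-1-ylsulfanyl]benzene
Product: 7 (4R)-4-benzyl-3-{[(1R,2R)-6,6-dimethyl-2-[(phenylsulfanyl)methyl]cyclohex-3-en-1-yl]carbonyl}-1,3-oxazolidin-2-one
Conditions: Me2AlCl (1.4 equiv), 6 (3 equiv), CH2Cl2, −40 → 0 °C
Reagents that add atoms: none
Why: Me2AlCl gives a cationic aluminium chelate across the two imide carbonyls, which holds the enoyl group s-cis and lowers its LUMO, so that a concerted but asynchronous normal-demand [4+2] cycloaddition with the (E)-diene should take place, the bond to the β-carbon being the more advanced. The closest known reactions are the aluminium-promoted Diels–Alder reactions of N-enoyl oxazolidinones and the AlCl3-promoted addition of penta-1,3-diene to 4-methylpent-3-en-2-one, which joins a diene CH2 terminus to a gem-dimethyl β-carbon in the same way. The cyclohexene ring is closed in the suprafacial [4+2] mode, both bonds forming in one transition state. The new stereocentre at ring C1 (the α-carbon) is set by the benzyl group of the (4R)-auxiliary, which shields one face of the chelated s-cis dienophile so that the diene adds to the other; the second new centre (the sulfanylmethyl carbon) follows the endo rule and is erased in step 7. "Ortho" regioselectivity is needed and is secured because the unsubstituted diene terminus, with the larger HOMO coefficient and the lower hindrance, pairs with the electrophilic, fully substituted β-carbon; facial selectivity is secured by the auxiliary, and minor diastereomers can be removed by chromatography or crystallisation. The thioether is a poor ligand for aluminium and carries no ionisable leaving group, so the diene should survive the Lewis acid.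

**Step 5**
Reactants: 7 (4R)-4-benzyl-3-{[(1R,2R)-6,6-dimethyl-2-[(phenylsulfanyl)methyl]cyclohex-3-en-1-yl]carbonyl}-1,3-oxazolidin-2-one
Product: 8 (4R)-4-benzyl-3-{[(1R,6R)-2,2-dimethyl-6-[(phenylsulfanyl)methyl]cyclohexyl]carbonyl}-1,3-oxazolidin-2-one
Conditions: 2-nitrobenzenesulfonohydrazide (excess), Et3N, CH2Cl2, rt
Reagents that add atoms: none
Why: diimide reduction (concerted syn transfer of H2) should saturate the cis-disubstituted ring alkene and, unlike a palladium-catalysed hydrogenation, is not poisoned by the thioether; no stereocentre is touched.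

**Step 6**
Reactants: 8 (4R)-4-benzyl-3-{[(1R,6R)-2,2-dimethyl-6-[(phenylsulfanyl)methyl]cyclohexyl]carbonyl}-1,3-oxazolidin-2-one
Product: 9 {(1R,6R)-2,2-dimethyl-6-[(phenylsulfanyl)methyl]cyclohexyl}methanol
Conditions: LiBH4, MeOH (1 equiv), THF, 0 °C → rt
Reagents that add atoms: none
Why: reductive cleavage of the N-acyl oxazolidinone by borohydride at the exocyclic carbonyl should give the primary alcohol and return auxiliary 1, without enolisation and hence without epimerisation at C1.

**Step 7**
Reactants: 9 {(1R,6R)-2,2-dimethyl-6-[(phenylsulfanyl)methyl]cyclohexyl}methanol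
Product: 11 [(1S)-2,2-dimethyl-6-methylidenecyclohexyl]methanol, via sulfoxide 10 (not isolated)
Conditions: mCPBA (1.0 equiv), CH2Cl2, −78 °C; then NaHCO3, toluene, 110 °C
Reagents that add atoms: none
Why: S-oxidation followed by thermal syn-elimination of the sulfoxide (sulfoxide pyrolysis) should give the exocyclic methylene regiospecifically, because the ring methine hydrogen is the only β-hydrogen; C1 is untouched and its descriptor changes from R to S only through the priority change at C6.

**Step 8**
Reactants: 11 [(1S)-2,2-dimethyl-6-methylidenecyclohexyl]methanol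
Product: 12 ({[(1S)-2,2-dimethyl-6-methylidenecyclohexyl]methyl}sulfanyl)benzene
Conditions: PhSSPh, n-Bu3P, THF, 50 °C
Reagents that add atoms: diphenyl disulfide, c1ccccc1SSc1ccccc1
Why: Mitsunobu-type phosphine–disulfide thioetherification (SN2 of thiolate on the alkoxyphosphonium ion) should convert the hindered primary alcohol without affecting the adjacent stereocentre.

**Step 9**
Reactants: 12 ({[(1S)-2,2-dimethyl-6-methylidenecyclohexyl]methyl}sulfanyl)benzene
Product: 13 ({[(1S)-2,2-dimethyl-6-methylidenecyclohexyl]methyl}sulfonyl)benzene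
Conditions: 30% H2O2, (NH4)6Mo7O24·4H2O (cat.), EtOH, 0 °C → rt
Reagents that add atoms: hydrogen peroxide, OO
Why: molybdate-catalysed peroxide oxidation of a sulfide to the sulfone should be chemoselective over the unactivated 1,1-disubstituted alkene.

**Step 10**
Reactants: 14 (2E)-3,7-dimethylocta-2,6-dien-1-yl acetate (geranyl acetate)
Product: 15 (2E,6E)-8-hydroxy-3,7-dimethylocta-2,6-dien-1-yl acetate
Conditions: SeO2 (cat.), t-BuOOH, salicylic acid (cat.), CH2Cl2, rt
Reagents that add atoms: tert-butyl hydroperoxide, CC(C)(C)OO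
Why: selenium dioxide allylic oxidation (ene reaction, then 2,3-sigmatropic shift) should hydroxylate the (E)-methyl group of the terminal trisubstituted alkene, the 2,3-alkene being deactivated by the allylic acetate.

**Step 11**
Reactants: 15 (2E,6E)-8-hydroxy-3,7-dimethylocta-2,6-dien-1-yl acetate
Product: 16 (2E,6E)-8-bromo-3,7-dimethylocta-2,6-dien-1-yl acetate
Conditions: CBr4, PPh3, CH2Cl2, 0 °C
Reagents that add atoms: carbon tetrabromide, BrC(Br)(Br)Br
Why: Appel bromination (SN2 at the primary allylic carbon) should give the bromide with the alkene geometry retained.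

**Step 12**
Reactants: 13 ({[(1S)-2,2-dimethyl-6-methylidenecyclohexyl]methyl}sulfonyl)benzene; 16 (2E,6E)-8-bromo-3,7-dimethylocta-2,6-dien-1-yl acetate
Product: 17 (2E,6E)-9-[(1S)-2,2-dimethyl-6-methylidenecyclohexyl]-3,7-dimethyl-9-(phenylsulfonyl)nona-2,6-dien-1-yl acetate (both configurations at C9)
Conditions: n-BuLi, THF, −78 °C; then 16, −78 → −40 °C
Reagents that add atoms: none
Why: alkylation of the α-sulfonyl carbanion (Julia-type fragment coupling) by the primary allylic bromide should outrun attack on the acetate at low temperature; the new sulfone-bearing centre is removed in step 13 and ring C1 is not acidic.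

**Step 13**
Reactants: 17 (2E,6E)-9-[(1S)-2,2-dimethyl-6-methylidenecyclohexyl]-3,7-dimethyl-9-(phenylsulfonyl)nona-2,6-dien-1-yl acetate
Product: 19 (2E,6E)-9-[(1S)-2,2-dimethyl-6-methylidenecyclohexyl]-3,7-dimethylnona-2,6-dien-1-ol, via hydroxy sulfone 18 (not isolated)
Conditions: K2CO3, MeOH, rt; then Na2HPO4, 6% Na(Hg), THF/MeOH, −20 °C
Reagents that add atoms: none
Why: methanolysis of the acetate followed by reductive desulfonylation with sodium amalgam (electron transfer, C–S cleavage, protonation) should leave the isolated alkenes and the allylic alcohol untouched.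

**Step 14**
Reactants: 19 (2E,6E)-9-[(1S)-2,2-dimethyl-6-methylidenecyclohexyl]-3,7-dimethylnona-2,6-dien-1-ol; 20 2,2-dimethyl-1,3-dioxane-4,6-dione
Product: 21 3-{[(2E,6E)-9-[(1S)-2,2-dimethyl-6-methylidenecyclohexyl]-3,7-dimethylnona-2,6-dien-1-yl]oxy}-3-oxopropanoic acid (target)
Conditions: toluene, 90 °C
Reagents that add atoms: none
Why: alcoholysis of the cyclic acylal (acyl transfer with loss of acetone) should give the malonic acid half-ester directly, with no protecting group.

**Compound list**

1 | (4R)-4-benzyl-1,3-oxazolidin-2-one | O=C1N[C@H](Cc2ccccc2)CO1 | starting material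
2 | 3-methylbut-2-enoyl chloride | CC(C)=CC(Cl)=O | starting material
3 | (4R)-4-benzyl-3-(3-methylbut-2-enoyl)-1,3-oxazolidin-2-one | CC(C)=CC(=O)N1[C@H](Cc2ccccc2)COC1=O | intermediate
4 | penta-1,4-dien-3-ol | C=CC(O)C=C | starting material
5 | (3E)-5-bromopenta-1,3-diene | C=C/C=C/CBr | intermediate
6 | [(2E)-penta-2,4-dien-1-ylsulfanyl]benzene | C=C/C=C/CSc1ccccc1 | intermediate
7 | (4R)-4-benzyl-3-{[(1R,2R)-6,6-dimethyl-2-[(phenylsulfanyl)methyl]cyclohex-3-en-1-yl]carbonyl}-1,3-oxazolidin-2-one | c1ccccc1SC[C@@H]2C=CCC(C)(C)[C@@H]2C(=O)N3[C@H](Cc4ccccc4)COC3=O | intermediate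
8 | (4R)-4-benzyl-3-{[(1R,6R)-2,2-dimethyl-6-[(phenylsulfanyl)methyl]cyclohexyl]carbonyl}-1,3-oxazolidin-2-one | c1ccccc1SC[C@@H]2CCCC(C)(C)[C@@H]2C(=O)N3[C@H](Cc4ccccc4)COC3=O | intermediate
9 | {(1R,6R)-2,2-dimethyl-6-[(phenylsulfanyl)methyl]cyclohexyl}methanol | c1ccccc1SC[C@@H]2CCCC(C)(C)[C@@H]2CO | intermediate
10 | {(1R,6R)-2,2-dimethyl-6-[(phenylsulfinyl)methyl]cyclohexyl}methanol (both configurations at sulfur) | O=S(C[C@@H]1CCCC(C)(C)[C@@H]1CO)c1ccccc1 | intermediate (not isolated)
11 | [(1S)-2,2-dimethyl-6-methylidenecyclohexyl]methanol | C=C1CCCC(C)(C)[C@@H]1CO | intermediate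
12 | ({[(1S)-2,2-dimethyl-6-methylidenecyclohexyl]methyl}sulfanyl)benzene | C=C1CCCC(C)(C)[C@@H]1CSc2ccccc2 | intermediate
13 | ({[(1S)-2,2-dimethyl-6-methylidenecyclohexyl]methyl}sulfonyl)benzene | C=C1CCCC(C)(C)[C@@H]1CS(=O)(=O)c2ccccc2 | intermediate
14 | (2E)-3,7-dimethylocta-2,6-dien-1-yl acetate | CC(C)=CCC/C(C)=C/COC(C)=O | starting material
15 | (2E,6E)-8-hydroxy-3,7-dimethylocta-2,6-dien-1-yl acetate | OC/C(C)=C/CC/C(C)=C/COC(C)=O | intermediate
16 | (2E,6E)-8-bromo-3,7-dimethylocta-2,6-dien-1-yl acetate | BrC/C(C)=C/CC/C(C)=C/COC(C)=O | intermediate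
17 | (2E,6E)-9-[(1S)-2,2-dimethyl-6-methylidenecyclohexyl]-3,7-dimethyl-9-(phenylsulfonyl)nona-2,6-dien-1-yl acetate (both configurations at C9) | C=C1CCCC(C)(C)[C@@H]1C(C/C(C)=C/CC/C(C)=C/COC(C)=O)S(=O)(=O)c2ccccc2 | intermediate
18 | (2E,6E)-9-[(1S)-2,2-dimethyl-6-methylidenecyclohexyl]-3,7-dimethyl-9-(phenylsulfonyl)nona-2,6-dien-1-ol (both configurations at C9) | C=C1CCCC(C)(C)[C@@H]1C(C/C(C)=C/CC/C(C)=C/CO)S(=O)(=O)c2ccccc2 | intermediate (not isolated)
19 | (2E,6E)-9-[(1S)-2,2-dimethyl-6-methylidenecyclohexyl]-3,7-dimethylnona-2,6-dien-1-ol | C=C1CCCC(C)(C)[C@@H]1CC/C(C)=C/CC/C(C)=C/CO | intermediate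
20 | 2,2-dimethyl-1,3-dioxane-4,6-dione | CC1(C)OC(=O)CC(=O)O1 | starting material
21 | 3-{[(2E,6E)-9-[(1S)-2,2-dimethyl-6-methylidenecyclohexyl]-3,7-dimethylnona-2,6-dien-1-yl]oxy}-3-oxopropanoic acid | C=C1CCCC(C)(C)[C@@H]1CC/C(C)=C/CC/C(C)=C/COC(=O)CC(=O)O | target

**Step count and risks**

Total step count: 14. Longest linear sequence: 11 steps (from 4 through steps 2, 3, 4, 5, 6, 7, 8, 9, 12, 13 and 14).

Step 4 is the most likely to fail. The β,β-disubstituted dienophile may react too slowly, so that the Lewis acid oligomerises the diene first, or the two faces may be discriminated incompletely. The fallback makes the same two ring bonds stepwise by polar chemistry; it sets out from imide F10 (made as in step 1, with the oxazolidinone enantiomer chosen for the face required in the ring closure to F5) and comes back at 11. Hydrobromination of pent-4-yn-1-ol (HBr, Et4NBr, CH2Cl2) should give 4-bromopent-4-en-1-ol F1, and bromination (CBr4, PPh3) 2,5-dibromopent-1-ene F2. Magnesium should insert into the alkyl bromide only, giving (4-bromopent-4-en-1-yl)magnesium bromide F3. CuBr·SMe2-catalysed conjugate addition of F3 to F10 in the presence of Me3SiCl builds the quaternary carbon and should give the silyl ketene N,O-acetal 4-benzyl-3-[(1Z)-7-bromo-3,3-dimethyl-1-(trimethylsilyloxy)octa-1,7-dien-1-yl]-1,3-oxazolidin-2-one F4, used crude. Intramolecular α-alkenylation (Pd(dba)2, P(t-Bu)3, ZnF2, DMF, 60 °C) should then close the ring on the face away from the benzyl group to give 4-benzyl-3-{[(1S)-2,2-dimethyl-6-methylidenecyclohexyl]carbonyl}-1,3-oxazolidin-2-one F5, and LiBH4 reduction of F5 gives 11.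

Step 6 is the second risk. The exocyclic carbonyl lies between a quaternary and a tertiary carbon, so hydride may attack the ring carbonyl instead and open the auxiliary. The fallback sets out from 8 and comes back at 9. Transacylation with the small, soft nucleophile EtSLi (from EtSH and n-BuLi, THF, 0 °C) should give S-ethyl (1R,6R)-2,2-dimethyl-6-[(phenylsulfanyl)methyl]cyclohexane-1-carbothioate F6 and return 1, and F6 is reduced with LiAlH4 to 9.

Step 12 is the third risk. C-alkylation of the hindered sulfonyl carbanion may be slow, so that attack on the acetate or elimination of the allylic bromide competes. The fallback replaces the sulfone coupling by a copper-catalysed coupling with reversed roles of the metals; it sets out from 11 and comes back at 19. Appel bromination (CBr4, PPh3) should give (1S)-1-(bromomethyl)-2,2-dimethyl-6-methylidenecyclohexane F7, and magnesium in THF {[(1S)-2,2-dimethyl-6-methylidenecyclohexyl]methyl}magnesium bromide F8. Li2CuCl4-catalysed coupling of F8 with 16 (THF, −78 → 0 °C) should give (2E,6E)-9-[(1S)-2,2-dimethyl-6-methylidenecyclohexyl]-3,7-dimethylnona-2,6-dien-1-yl acetate F9, and methanolysis (K2CO3, MeOH) gives 19.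

**Further compounds**

F1 | step 4 | 4-bromopent-4-en-1-ol | OCCCC(Br)=C
F2 | step 4 | 2,5-dibromopent-1-ene | BrCCCC(Br)=C
F3 | step 4 | (4-bromopent-4-en-1-yl)magnesium bromide | Br[Mg]CCCC(Br)=C
F4 | step 4 | 4-benzyl-3-[(1Z)-7-bromo-3,3-dimethyl-1-(trimethylsilyloxy)octa-1,7-dien-1-yl]-1,3-oxazolidin-2-one | C=C(Br)CCCC(C)(C)/C=C(\O[Si](C)(C)C)N1C(Cc2ccccc2)COC1=O
F5 | step 4 | 4-benzyl-3-{[(1S)-2,2-dimethyl-6-methylidenecyclohexyl]carbonyl}-1,3-oxazolidin-2-one | C=C1CCCC(C)(C)[C@@H]1C(=O)N2C(Cc3ccccc3)COC2=O
F6 | step 6 | S-ethyl (1R,6R)-2,2-dimethyl-6-[(phenylsulfanyl)methyl]cyclohexane-1-carbothioate | c1ccccc1SC[C@@H]2CCCC(C)(C)[C@@H]2C(=O)SCC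
F7 | step 12 | (1S)-1-(bromomethyl)-2,2-dimethyl-6-methylidenecyclohexane | C=C1CCCC(C)(C)[C@@H]1CBr
F8 | step 12 | {[(1S)-2,2-dimethyl-6-methylidenecyclohexyl]methyl}magnesium bromide | C=C1CCCC(C)(C)[C@@H]1C[Mg]Br
F9 | step 12 | (2E,6E)-9-[(1S)-2,2-dimethyl-6-methylidenecyclohexyl]-3,7-dimethylnona-2,6-dien-1-yl acetate | C=C1CCCC(C)(C)[C@@H]1CC/C(C)=C/CC/C(C)=C/COC(C)=O
F10 | step 4 | 4-benzyl-3-(3-methylbut-2-enoyl)-1,3-oxazolidin-2-one (one enantiomer; configuration of the auxiliary not encoded in the SMILES of F4, F5 and F10) | CC(C)=CC(=O)N1C(Cc2ccccc2)COC1=O
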